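**Strategy.** Everything rests on closing the butenolide (ring C) last by exploiting the 1,2-relationship of the C13 ketone and the C16 hydroxyl in the side chain. (Triphenylphosphoranylidene)ketene acylates O16 and the resulting ester ylide olefinates C13 in the same flask, so the C16–O–C15 ester bond and the C13=C14 alkene form in one neutral operation that spares the C3 ketone, the C19 ester and both silyl ethers. The precursor is the bis-silylated bicyclic core (rings A and B with the C5=C10 alkene) bearing this ketol; it is reached from (S)-carvone through cuprate addition–propargylation, Diels–Alder annulation of ring A and C6-controlled hydroxymethylation at C4.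

Key step: step 17

Remark: atom numbers follow the halimane skeleton of the target (ring A = C1–C5, C10; ring B = C5–C10; side chain C11–C16; C17 on C8, C18 and C19 on C4, C20 on C9), α is the face of the C6 oxygen, β the face of the C8 and C9 methyl groups, and compounds 2 and 30 are taken as purchasable.

Step 1
Reactants: 1 (S)-carvone; 2 (3-bromoprop-1-yn-1-yl)triisopropylsilane
Product: 4 propargylated dimethyl ketone, via lithium enolate 3 (not isolated)
Conditions: Me2CuLi (MeLi, CuI), Et2O, −78 → 0 °C; then 2, DMPU, THF, 0 °C → rt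
Reagents that add atoms: lithium dimethylcuprate, [Li+].C[Cu-]C
Why: The cuprate delivers methyl to C8 anti to the C6 isopropenyl group and the resulting enolate is alkylated at C9 by the propargylic bromide anti to the new C8 methyl, so the C8 and C9 methyl groups end cis (conjugate addition followed by enolate alkylation).

Step 2
Reactants: 4 propargylated dimethyl ketone
Product: 7 β-hydroxy ketone, via methoxy hydroperoxide 5 (not isolated), via acetate 6 (not isolated)
Conditions: O3, CH2Cl2/MeOH, −78 °C; Ac2O, Et3N, DMAP, −78 °C → rt; then K2CO3, MeOH, 0 °C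
Reagents that add atoms: ozone, [O-][O+]=O
Why: Ozone cleaves only the electron-rich isopropenyl alkene, the methoxy hydroperoxide is acetylated and rearranges with migration of C6 to oxygen with retention (Criegee rearrangement), and cold methanolysis of the acetate frees the C6 hydroxyl before β-elimination can compete.

Step 3
Reactants: 7 β-hydroxy ketone
Product: 8 triethylsilyl ether
Conditions: Et3SiCl, imidazole, DMF, 0 °C → rt
Reagents that add atoms: chlorotriethylsilane, CC[Si](Cl)(CC)CC
Why: Silylation masks the β-hydroxyl so that the ketone can be enolised in the next step (silyl ether formation).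

Step 4
Reactants: 8 triethylsilyl ether
Product: 9 enol triflate
Conditions: LiN(SiMe3)2, THF, −78 °C; then N-(5-chloropyridin-2-yl)bis(trifluoromethanesulfonimide), −78 → −20 °C
Reagents that add atoms: N-(5-chloropyridin-2-yl)bis(trifluoromethanesulfonimide), O=S(=O)(N(c1ccc(Cl)cn1)S(=O)(=O)C(F)(F)F)C(F)(F)F
Why: C5 is the only enolisable position because C9 is quaternary, and the lithium enolate, which keeps its β-silyloxy group at low temperature, is trapped on oxygen by the triflimide (enol triflate formation).

Step 5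
Reactants: 9 enol triflate
Product: 10 vinyl diene
Conditions: Bu3SnCH=CH2, Pd(PPh3)4 (5 mol%), LiCl, THF, 65 °C
Reagents that add atoms: tributyl(vinyl)stannane, C=C[Sn](CCCC)(CCCC)CCCC
Why: Stille coupling of the enol triflate with the vinylstannane, assisted by chloride, places C1 and C2 on C10 and completes the semicyclic diene C5=C10–C1=C2.

Step 6
Reactants: 10 vinyl diene; 11 ethyl 2-methylbuta-2,3-dienoate
Product: 13 hydroxy cycloadduct, via silylated cycloadduct 12 (not isolated)
Conditions: 11 (3 equiv), BHT, toluene, 110 °C (sealed tube); then PPTS, MeOH, rt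
Reagents that add atoms: none
Why: The quaternary C9 holds the vinyl group s-cis, and the [4+2] cycloaddition across the conjugated C=C of the allenoate joins the ester-bearing carbon C4 to the ring terminus C5 and C3 to C2, as expected for 1-vinylcyclohexene dienes, which closes ring A with C3 as an exocyclic methylene; the configurations formed at C4 and C5 are immaterial because both centres are reset later, and mild acid methanolysis then removes only the triethylsilyl ether (Diels–Alder reaction, silyl ether cleavage).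

Step 7
Reactants: 13 hydroxy cycloadduct
Product: 15 conjugated enone ester, via unconjugated ketone 14 (not isolated)
Conditions: Dess–Martin periodinane, pyridine, CH2Cl2, 0 °C → rt; then Bu4NF, THF, 0 °C → rt
Reagents that add atoms: none
Why: Oxidation gives the C6 ketone, whose C5 hydrogen is both α to the carbonyl and allylic, so fluoride-mediated enolisation moves the alkene into conjugation as the tetrasubstituted C5=C10 enone (erasing C5 and the old C6 centre) while the same reagent cleaves the alkynyl silane (alcohol oxidation, alkene conjugation, alkynylsilane cleavage).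

Step 8
Reactants: 15 conjugated enone ester
Product: 16 allylic alcohol (6S)
Conditions: (R)-2-methyl-CBS-oxazaborolidine, catecholborane, toluene, −78 → −40 °C
Reagents that add atoms: none
Why: Corey–Bakshi–Shibata reduction under reagent control treats the fully substituted alkenyl carbon C5 as the large group, so the (R)-catalyst should give the 6S (α) allylic alcohol whatever the configuration at C4, while the ester, the methylene and the alkyne are left alone.

Step 9
Reactants: 16 allylic alcohol (6S)
Product: 17 C6 tert-butyldimethylsilyl ether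
Conditions: t-BuMe2SiOTf, 2,6-lutidine, CH2Cl2, −78 → 0 °C
Reagents that add atoms: tert-butyldimethylsilyl trifluoromethanesulfonate, CC(C)(C)[Si](C)(C)OS(=O)(=O)C(F)(F)F
Why: The silyl triflate protects the hindered allylic alcohol promptly, which prevents lactonisation onto the neighbouring ester and installs the group that later directs the C4 alkylation (silyl ether formation).

Step 10
Reactants: 17 C6 tert-butyldimethylsilyl ether
Product: 19 β-keto ester, via diol 18 (not isolated)
Conditions: OsO4 (2 mol%), NaIO4, 2,6-lutidine, dioxane/H2O, rt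
Reagents that add atoms: osmium tetroxide, O=[Os](=O)(=O)=O; NaIO4, [Na+].[O-]I(=O)(=O)=O
Why: Osmium tetroxide dihydroxylates the accessible 1,1-disubstituted C3 methylene far faster than the C5=C10 alkene flanked by two quaternary carbons or the alkyne, and periodate cleaves the diol to the C3 ketone (Lemieux–Johnson oxidation).

Step 11
Reactants: 19 β-keto ester
Product: 20 4-methyl ketone
Conditions: LiCl, H2O, DMSO, 150 °C
Reagents that add atoms: none
Why: Chloride dealkylates the non-enolisable β-keto ester and the carboxylate loses carbon dioxide (Krapcho dealkoxycarbonylation), which removes the ester that served only to activate the dienophile and converges both C4 epimers on one ketone, any conjugated 4-ene tautomer being funnelled through the same dienolate in the next step.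

Step 12
Reactants: 20 4-methyl ketone
Product: 22 hydroxymethyl ketone (4S), via potassium dienolate 21 (not isolated)
Conditions: KN(SiMe3)2 (0.98 equiv), THF, −78 → 0 °C; then CH2O (anhydrous, THF), −78 °C; AcOH, −78 °C
Reagents that add atoms: formaldehyde, C=O
Why: Equilibration gives the conjugated C3=C4–C5=C10 dienolate, in which the in-plane C4 methyl forces the neighbouring C6 silyloxy group pseudoaxial on the α face, so formaldehyde should add to C4 from the β face and set the quaternary centre as 4S with C19 β and C18 α (aldol hydroxymethylation of a thermodynamic dienolate, quenched cold to avoid retro-aldol).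

Step 13
Reactants: 23 3-(4-hydroxyphenyl)propanoic acid
Product: 25 silyl-protected acid, via bis-silyl compound 24 (not isolated)
Conditions: t-BuMe2SiCl, imidazole, DMF, rt; then K2CO3 (cat.), MeOH/THF/H2O, rt
Reagents that add atoms: tert-butylchlorodimethylsilane, CC(C)(C)[Si](C)(C)Cl
Why: Both acidic hydroxyls are silylated and the labile silyl ester is then hydrolysed selectively, leaving the phenol protected and the acid free (silylation, selective silyl ester cleavage).

Step 14
Reactants: 22 hydroxymethyl ketone (4S); 25 silyl-protected acid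
Product: 26 C19 ester
Conditions: EDC·HCl, DMAP, CH2Cl2, 0 °C → rt
Reagents that add atoms: none
Why: Carbodiimide activation with DMAP catalysis acylates the neopentyl primary C19 alcohol under conditions too mild for retro-aldol loss of formaldehyde (Steglich esterification).

Step 15
Reactants: 26 C19 ester
Product: 28 C13 aldehyde, via alkenylborane 27 (not isolated)
Conditions: (c-C6H11)2BH, THF, 0 °C; then H2O2, pH 7 phosphate buffer, 0 °C → rt
Reagents that add atoms: hydrogen peroxide, OO
Why: Dicyclohexylborane adds once and anti-Markovnikov to the terminal alkyne much faster than it reduces the hindered C3 ketone or touches the tetrasubstituted alkene, and buffered oxidation of the alkenylborane gives the C13 aldehyde (alkyne hydroboration–oxidation).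

Step 16
Reactants: 28 C13 aldehyde
Product: 29 C13/C16 ketol
Conditions: (CH2O)n, 3-benzyl-5-(2-hydroxyethyl)-4-methylthiazolium chloride (20 mol%), i-Pr2NEt, THF, 60 °C
Reagents that add atoms: formaldehyde (as paraformaldehyde), C=O
Why: The thiazolylidene carbene turns the aldehyde into its acyl anion equivalent, which adds to formaldehyde and so delivers the C13 ketone with the free C16 hydroxyl directly and without a protecting group (carbene-catalysed crossed acyloin hydroxymethylation of an aldehyde).

Step 17
Reactants: 29 C13/C16 ketol; 30 (triphenylphosphoranylidene)ketene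
Product: 32 bis-silyl butenolide, via ester ylide 31 (not isolated)
Conditions: 30 (1.3 equiv), toluene, 80 °C
Reagents that add atoms: none
Why: The C16 hydroxyl, the only free hydroxyl in 29, adds to the central ketene carbon of the cumulated ylide and gives the stabilised ester ylide 31, which forms the C16–O–C15 bond. The ylide carbon C14 then attacks the adjacent C13 carbonyl in a 5-exo-trig closure, and collapse of the oxaphosphetane with loss of triphenylphosphine oxide leaves the C13=C14 alkene inside the new lactone ring C (intramolecular Wittig olefination). The closest known reaction type is the conversion of α-hydroxy ketones into butenolides with this ylide, as applied to 21-hydroxy-20-keto steroids on the way to cardenolides. No stereocentre is formed. Only chemoselectivity is needed, and the substrate secures it: the C6 and phenolic oxygens are silylated, and the tethered ylide reaches C13 through a five-membered transition state whereas the hindered C3 ketone would demand a medium ring. The medium stays neutral, so the C16 hydrogens and the conjugated alkene of the product are not isomerised and the C19 ester and the silyl ethers persist.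

Step 18
Reactants: 32 bis-silyl butenolide
Product: 33 target CNP0301014.1
Conditions: HF·pyridine, pyridine, THF, 0 °C → rt
Reagents that add atoms: none
Why: Buffered hydrogen fluoride cleaves the aryl and the allylic secondary silyl ethers under mildly acidic conditions that leave the base-sensitive butenolide, the C19 ester and the β-acyloxy ketone untouched (fluoride-mediated desilylation).

**Compound list**

1 | (S)-carvone, (5S)-2-methyl-5-(prop-1-en-2-yl)cyclohex-2-en-1-one | CC1=CC[C@@H](CC1=O)C(C)=C | starting material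
2 | (3-bromoprop-1-yn-1-yl)triisopropylsilane | BrCC#C[Si](C(C)C)(C(C)C)C(C)C | starting material
3 | lithium (3S,5S)-2,3-dimethyl-5-(prop-1-en-2-yl)cyclohex-1-en-1-olate | C[C@H]1C[C@H](C(C)=C)CC(O[Li])=C1C | intermediate
4 | (2R,3S,5S)-2,3-dimethyl-5-(prop-1-en-2-yl)-2-[3-(triisopropylsilyl)prop-2-yn-1-yl]cyclohexan-1-one (C8 and C9 methyls β, propargyl and isopropenyl α) | C[C@H]1C[C@H](C(C)=C)CC(=O)[C@]1(C)CC#C[Si](C(C)C)(C(C)C)C(C)C | intermediate
5 | (2R,3S,5S)-5-(1-hydroperoxy-1-methoxyethyl)-2,3-dimethyl-2-[3-(triisopropylsilyl)prop-2-yn-1-yl]cyclohexan-1-one (either configuration at the peroxy carbon) | C[C@H]1C[C@H](C(C)(OC)OO)CC(=O)[C@]1(C)CC#C[Si](C(C)C)(C(C)C)C(C)C | intermediate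
6 | (2R,3S,5S)-5-acetoxy-2,3-dimethyl-2-[3-(triisopropylsilyl)prop-2-yn-1-yl]cyclohexan-1-one | C[C@H]1C[C@H](OC(C)=O)CC(=O)[C@]1(C)CC#C[Si](C(C)C)(C(C)C)C(C)C | intermediate
7 | (2R,3S,5S)-5-hydroxy-2,3-dimethyl-2-[3-(triisopropylsilyl)prop-2-yn-1-yl]cyclohexan-1-one | C[C@H]1C[C@H](O)CC(=O)[C@]1(C)CC#C[Si](C(C)C)(C(C)C)C(C)C | intermediate
8 | (2R,3S,5S)-2,3-dimethyl-5-(triethylsilyloxy)-2-[3-(triisopropylsilyl)prop-2-yn-1-yl]cyclohexan-1-one | C[C@H]1C[C@H](O[Si](CC)(CC)CC)CC(=O)[C@]1(C)CC#C[Si](C(C)C)(C(C)C)C(C)C | intermediate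
9 | ring B enol triflate: C10 triflyloxy, C5=C10 alkene, C6 α-triethylsilyloxy, C8 β-methyl, C9 β-methyl and α-(silylpropargyl) | C[C@H]1C[C@H](O[Si](CC)(CC)CC)C=C(OS(=O)(=O)C(F)(F)F)[C@]1(C)CC#C[Si](C(C)C)(C(C)C)C(C)C | intermediate
10 | ring B diene: as 9 with ethenyl (C1=C2) on C10 in place of the triflate | C[C@H]1C[C@H](O[Si](CC)(CC)CC)C=C(C=C)[C@]1(C)CC#C[Si](C(C)C)(C(C)C)C(C)C | intermediate
11 | ethyl 2-methylbuta-2,3-dienoate | C=C=C(C)C(=O)OCC | starting material
12 | cycloadduct triethylsilyl ether: rings A and B, C1=C10 alkene, C3 exocyclic methylene, C4 methyl and ethoxycarbonyl, C5–H (isomer from β-face, ester-endo addition drawn; C4/C5 stereoisomers carried on) | C[C@H]1C[C@H](O[Si](CC)(CC)CC)[C@@H]2C(=CCC(=C)[C@]2(C)C(=O)OCC)[C@]1(C)CC#C[Si](C(C)C)(C(C)C)C(C)C | intermediate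
13 | hydroxy cycloadduct: 12 with free 6α-hydroxyl | C[C@H]1C[C@H](O)[C@@H]2C(=CCC(=C)[C@]2(C)C(=O)OCC)[C@]1(C)CC#C[Si](C(C)C)(C(C)C)C(C)C | intermediate
14 | unconjugated C6 ketone of 13 (C1=C10 alkene, C5–H) | C[C@H]1CC(=O)[C@@H]2C(=CCC(=C)[C@]2(C)C(=O)OCC)[C@]1(C)CC#C[Si](C(C)C)(C(C)C)C(C)C | intermediate
15 | enone ester: C6 ketone conjugated with C5=C10, C3 methylene, C4 methyl and ethoxycarbonyl (β-ester epimer drawn; C4 epimer reacts alike), C9 α-propargyl with free alkyne | C[C@H]1CC(=O)C2=C(CCC(=C)[C@]2(C)C(=O)OCC)[C@]1(C)CC#C | intermediate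
16 | 6α-allylic alcohol (6S) of 15 | C[C@H]1C[C@H](O)C2=C(CCC(=C)[C@]2(C)C(=O)OCC)[C@]1(C)CC#C | intermediate
17 | 6α-tert-butyldimethylsilyl ether of 16 | C[C@H]1C[C@H](O[Si](C)(C)C(C)(C)C)C2=C(CCC(=C)[C@]2(C)C(=O)OCC)[C@]1(C)CC#C | intermediate
18 | C3 diol of 17 (C3 hydroxyl and hydroxymethyl; either C3 configuration) | C[C@H]1C[C@H](O[Si](C)(C)C(C)(C)C)C2=C(CCC(O)(CO)[C@]2(C)C(=O)OCC)[C@]1(C)CC#C | intermediate
19 | β-keto ester: C3 ketone, C4 methyl and ethoxycarbonyl | C[C@H]1C[C@H](O[Si](C)(C)C(C)(C)C)C2=C(CCC(=O)[C@]2(C)C(=O)OCC)[C@]1(C)CC#C | intermediate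
20 | 4-methyl-3-ketone with C5=C10 alkene and 6α-silyloxy group (C4 epimerisable, not defined) | C[C@H]1C[C@H](O[Si](C)(C)C(C)(C)C)C2=C(CCC(=O)C2C)[C@]1(C)CC#C | intermediate
21 | potassium C3=C4, C5=C10 dienolate of 20 | C[C@H]1C[C@H](O[Si](C)(C)C(C)(C)C)C2=C(CCC(O[K])=C2C)[C@]1(C)CC#C | intermediate
22 | (4S)-hydroxymethyl ketone: C3 ketone, C4 α-methyl (C18) and β-hydroxymethyl (C19) | C[C@H]1C[C@H](O[Si](C)(C)C(C)(C)C)C2=C(CCC(=O)[C@]2(C)CO)[C@]1(C)CC#C | intermediate
23 | 3-(4-hydroxyphenyl)propanoic acid | OC(=O)CCc1ccc(O)cc1 | starting material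
24 | tert-butyldimethylsilyl 3-[4-(tert-butyldimethylsilyloxy)phenyl]propanoate | CC(C)(C)[Si](C)(C)OC(=O)CCc1ccc(O[Si](C)(C)C(C)(C)C)cc1 | intermediate
25 | 3-[4-(tert-butyldimethylsilyloxy)phenyl]propanoic acid | OC(=O)CCc1ccc(O[Si](C)(C)C(C)(C)C)cc1 | intermediate
26 | C19 ester of 22 with acid 25 (terminal alkyne retained) | C[C@H]1C[C@H](O[Si](C)(C)C(C)(C)C)C2=C(CCC(=O)[C@]2(C)COC(=O)CCc2ccc(O[Si](C)(C)C(C)(C)C)cc2)[C@]1(C)CC#C | intermediate
27 | (E)-alkenyl dicyclohexylborane from 26 (boron on C13) | C[C@H]1C[C@H](O[Si](C)(C)C(C)(C)C)C2=C(CCC(=O)[C@]2(C)COC(=O)CCc2ccc(O[Si](C)(C)C(C)(C)C)cc2)[C@]1(C)C/C=C/B(C1CCCCC1)C1CCCCC1 | intermediate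
28 | C13 aldehyde (side chain C11H2–C12H2–C13HO) | C[C@H]1C[C@H](O[Si](C)(C)C(C)(C)C)C2=C(CCC(=O)[C@]2(C)COC(=O)CCc2ccc(O[Si](C)(C)C(C)(C)C)cc2)[C@]1(C)CCC=O | intermediate
29 | ketol precursor: C13 ketone with C16 hydroxyl, C6 and phenol as tert-butyldimethylsilyl ethers | C[C@H]1C[C@H](O[Si](C)(C)C(C)(C)C)C2=C(CCC(=O)[C@]2(C)COC(=O)CCc2ccc(O[Si](C)(C)C(C)(C)C)cc2)[C@]1(C)CCC(=O)CO | intermediate
30 | (triphenylphosphoranylidene)ketene | O=C=C=P(c1ccccc1)(c1ccccc1)c1ccccc1 | starting material
31 | O16 (triphenylphosphoranylidene)acetate of 29 (ester ylide) | C[C@H]1C[C@H](O[Si](C)(C)C(C)(C)C)C2=C(CCC(=O)[C@]2(C)COC(=O)CCc2ccc(O[Si](C)(C)C(C)(C)C)cc2)[C@]1(C)CCC(=O)COC(=O)C=P(c1ccccc1)(c1ccccc1)c1ccccc1 | intermediate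
32 | bis(tert-butyldimethylsilyl) ether of the target (butenolide closed) | C[C@H]1C[C@H](O[Si](C)(C)C(C)(C)C)C2=C(CCC(=O)[C@]2(C)COC(=O)CCc2ccc(O[Si](C)(C)C(C)(C)C)cc2)[C@]1(C)CCC1=CC(=O)OC1 | intermediate
33 | CNP0301014.1 (4S,6S,8S,9R) | C[C@H]1C[C@H](O)C2=C(CCC(=O)[C@]2(C)COC(=O)CCc2ccc(O)cc2)[C@]1(C)CCC1=CC(=O)OC1 | target

**Step count.** Total: 18 steps. Longest linear sequence: 17 steps (steps 1–12 and 14–18, from (S)-carvone); step 13 prepares the acid partner.

**Steps most likely to fail**

Step 12 (hydroxymethylation at C4). Enolisation may take place at C2 instead of C4, formaldehyde may approach from the α face, or the new hydroxymethyl group may be lost again by retro-aldol cleavage on work-up. The fallback keeps the ester carbon delivered by the cycloaddition as C19 and sets out from 17. Reduction with LiAlH4 (THF, 0 °C) gives the neopentyl alcohols, from which the 4S epimer, C19 alcohol F1, is separated. Steglich esterification with 25 gives the ester F2. Dicyclohexylborane adds to the alkyne to give the alkenylborane F3, and buffered peroxide turns it into the aldehyde F4, which still carries the C3 methylene. Lemieux–Johnson cleavage (OsO4, NaIO4) through the diol F5 then returns to the route at 28. This path uses only the fraction of 17 that carries the ester on the β face.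

Step 6 (Diels–Alder annulation). Bond formation at the hindered ring terminus C5 may be slow, so that the allenoate oligomerises, or the ester-bearing carbon may bond to C2 instead of C5. The fallback fixes the regiochemistry by a tether and sets out from 10. PPTS in methanol removes only the triethylsilyl group and gives the dienol F6. The acid 2-methylbuta-2,3-dienoic acid F7 (from 11 with LiOH, THF/H2O, 0 °C) is coupled to it with DCC and DMAP to give the C6 allenoate ester F8. Heating in toluene (130–150 °C) closes ring A intramolecularly, the short ester tether forcing the ester-bearing carbon onto C5, and gives the tricyclic lactone F9. Saponification with KOH gives the potassium carboxylate F10, which is alkylated in the same flask with iodoethane in DMF and returns to the route at 13 (as C4/C5 stereoisomers, which converge as before).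

Step 16 (carbene-catalysed hydroxymethylation). Self-condensation of the aldehyde to an acyloin or attack of the carbene on other carbonyl groups may outrun the crossed reaction with formaldehyde. The fallback builds the ketol through a diazoketone and sets out from 28. Chlorite oxidation (NaClO2, NaH2PO4, 2-methylbut-2-ene) gives the C13 carboxylic acid F11. Oxalyl chloride with catalytic DMF gives the acid chloride F12, which reacts with Me3SiCHN2 to give the diazoketone F13. Brief treatment with CF3CO2H at 0 °C gives the trifluoroacetoxy ketone F14, and NaHCO3 in methanol cleaves the trifluoroacetate and returns to the route at 29.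

**Further compounds**

F1 | step 12 | (4S) C19 alcohol with C3 methylene, 6α-silyl ether and terminal alkyne | C[C@H]1C[C@H](O[Si](C)(C)C(C)(C)C)C2=C(CCC(=C)[C@]2(C)CO)[C@]1(C)CC#C
F2 | step 12 | C19 ester of F1 with acid 25 | C[C@H]1C[C@H](O[Si](C)(C)C(C)(C)C)C2=C(CCC(=C)[C@]2(C)COC(=O)CCc2ccc(O[Si](C)(C)C(C)(C)C)cc2)[C@]1(C)CC#C
F3 | step 12 | (E)-alkenyl dicyclohexylborane from F2 | C[C@H]1C[C@H](O[Si](C)(C)C(C)(C)C)C2=C(CCC(=C)[C@]2(C)COC(=O)CCc2ccc(O[Si](C)(C)C(C)(C)C)cc2)[C@]1(C)C/C=C/B(C1CCCCC1)C1CCCCC1
F4 | step 12 | C13 aldehyde with C3 methylene | C[C@H]1C[C@H](O[Si](C)(C)C(C)(C)C)C2=C(CCC(=C)[C@]2(C)COC(=O)CCc2ccc(O[Si](C)(C)C(C)(C)C)cc2)[C@]1(C)CCC=O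
F5 | step 12 | C3 diol of F4 | C[C@H]1C[C@H](O[Si](C)(C)C(C)(C)C)C2=C(CCC(O)(CO)[C@]2(C)COC(=O)CCc2ccc(O[Si](C)(C)C(C)(C)C)cc2)[C@]1(C)CCC=O
F6 | step 6 | dienol: 10 with free 6α-hydroxyl | C[C@H]1C[C@H](O)C=C(C=C)[C@]1(C)CC#C[Si](C(C)C)(C(C)C)C(C)C
F7 | step 6 | 2-methylbuta-2,3-dienoic acid | C=C=C(C)C(O)=O
F8 | step 6 | C6 2-methylbuta-2,3-dienoate of F6 | C[C@H]1C[C@H](OC(=O)C(C)=C=C)C=C(C=C)[C@]1(C)CC#C[Si](C(C)C)(C(C)C)C(C)C
F9 | step 6 | tricyclic lactone (C19 carbonyl bound to O6; C1=C10 alkene, C3 methylene) | C[C@H]1C[C@@H]2OC(=O)C3(C)C(=C)CC=C(C23)[C@]1(C)CC#C[Si](C(C)C)(C(C)C)C(C)C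
F10 | step 6 | potassium carboxylate from F9 | C[C@H]1C[C@H](O)C2C(=CCC(=C)C2(C)C(=O)[O-])[C@]1(C)CC#C[Si](C(C)C)(C(C)C)C(C)C.[K+]
F11 | step 16 | C13 carboxylic acid | C[C@H]1C[C@H](O[Si](C)(C)C(C)(C)C)C2=C(CCC(=O)[C@]2(C)COC(=O)CCc2ccc(O[Si](C)(C)C(C)(C)C)cc2)[C@]1(C)CCC(O)=O
F12 | step 16 | C13 acid chloride | C[C@H]1C[C@H](O[Si](C)(C)C(C)(C)C)C2=C(CCC(=O)[C@]2(C)COC(=O)CCc2ccc(O[Si](C)(C)C(C)(C)C)cc2)[C@]1(C)CCC(Cl)=O
F13 | step 16 | diazoketone (C13 ketone, C16 diazo carbon) | C[C@H]1C[C@H](O[Si](C)(C)C(C)(C)C)C2=C(CCC(=O)[C@]2(C)COC(=O)CCc2ccc(O[Si](C)(C)C(C)(C)C)cc2)[C@]1(C)CCC(=O)C=[N+]=[N-]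
F14 | step 16 | C16 trifluoroacetate of 29 | C[C@H]1C[C@H](O[Si](C)(C)C(C)(C)C)C2=C(CCC(=O)[C@]2(C)COC(=O)CCc2ccc(O[Si](C)(C)C(C)(C)C)cc2)[C@]1(C)CCC(=O)COC(=O)C(F)(F)F
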